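Time is the cheap remedy, so the first question about Thursday's flask is whether waiting buys anything.

| flask | X | J | remark | time |
|---|---|---|---|---|
| Thursday's | 1.6 M | 1.12 M | the very flask that is asked about, followed so far |  |
| Wednesday's | 1.6 M | 1.7 M | run made earlier |  |
| flask | 1.6 M | 1.12 M |  | 15 min |

| run | time / min | Z / % | X / % |
|---|---|---|---|
| Thursday's | 3.00 | 42 | 25 |
| Thursday's | 6.00 | 65 | 17 |
| Thursday's | 10.0 | 67 | 13 |
| Thursday's | 12.0 | 70 | 15 |
| Wednesday's | 0.833 | 14 | 38 |
| Wednesday's | 2.00 | 44 | 25 |
| Wednesday's | 5.00 | 75 | 7 |
| Wednesday's | 10.0 | 91 | 8 |

(scatter of a reading: 2 percentage points)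

- blue: at 15 min take out 90 % of the Z then present, then wait 30 min
- grey: at 15 min add J, 50.0 % of the amount charged, then wait 30 min
- red: change nothing and wait 30 min more
- ochre: at 15 min add X, 50.0 % of the amount charged, then wait 30 min

- Z that was removed still counts
- the analysis behind the earlier runs scatters by 2 percentage points, standard deviation
- additions bring no volume worth counting

- Z, in percent of the X first charged, at 15 min
- the remedy with the largest gain of Z, or "none" below 2 percentage points (blue / grey / red / ochre / none)
- Z present, with what was taken out counted in, in percent of the X first charged, after red
- Z present, with what was taken out counted in, in percent of the X first charged, after ochre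

Two people stand at the board. The timer reads Thursday's flask as merely slow. Over its last two readings, Wednesday's flask closed its gap to the full charge with a time constant of 4.89 min. Thursday's flask has less J and will be slower, he grants, but 30 min is 6.13 such constants, and X still reads 15 %. So he expects Z to climb by waiting, and he picks red.

The counter says every Z costs one J, and she works in fractions of the X charge. Her quantity is the J ceiling, the J charged divided by the X charged, which, while it lies below the whole charge, is the most Z a flask can show as a fraction of the X charged, with J as the limiting reagent: for Thursday's flask 70.0 %. Thursday's last reading of Z, 70 %, stands at that ceiling, within a scatter of 2 percentage points. Wednesday's ceiling is 106 %, above the whole charge, and its Z of 91 % has passed Thursday's ceiling. Grey lifts Thursday's ceiling to 105 %. Red, blue and ochre leave it where it stands, since added X brings no J and Z is reckoned on the X first charged.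

The forecast sides with her: Z 69.5 % at 15 min, 70 % after red, 70.5 % after ochre, and grey as the best remedy; of blue it says that "the limit is stoichiometric, not equilibrium".

The flask gives Z 69.5 %, 70.0 % after red and 70.0 % after ochre. Grey wins with a gain of 29 points, more than the 0.49 points of red.

    X ⇌ G (K = 1.10, k = 0.240 s⁻¹)
    J → D (k = 0.0120 s⁻¹)
    G + D → Z (k = 0.0200 M⁻¹ s⁻¹)

The flask has a step the ceiling doesn't name, J becoming D, but at 15.0 min J stands at 0 % of its charge and the D left, 0.00786 M, is 0.492 % of the X charge, the size of red's gain. The consumption of J is the main reason for the shortfall of Thursday's flask from the whole charge: without it Z reaches 100 %, against 69.5 % at the ceiling of 70.0 %. The timer's view holds in Wednesday's flask, whose ceiling tops the charge and whose Z climbs from 91.5 % at its last reading to 95.5 % at 15 min. The neighbour of Thursday's flask charged with 0.28 M of J has a ceiling of 17.5 % and shows Z 17.5 % at 15 min.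

The readings are calculated with made-up constants.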